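## Analysis of the target

The target is a daucane sesquiterpenoid ester. A cyclopentane (ring A, C1–C5) is trans-fused to a cycloheptane (ring B, C5–C10 and C1), with a vanillate on O6. It has five stereocentres, (1R,4R,5S,6S,9S) in daucane numbering. The C1 methyl and the C4 hydroxyl lie on one face (β); H5, the C6 acyloxy group, the C9 hydroxyl and the C4 isopropyl group lie on the other (α). The ring fusion is therefore trans, and H5 and O6 are cis.

C5 is flanked by two fully substituted carbons (C1 quaternary, C4 a tertiary carbinol), so every bond made to C5 is made in a crowded place. The tertiary carbinol can ionise or eliminate. The C8 exocyclic methylene next to the C9 allylic alcohol can isomerise or transpose. The aryl ester sits among three hydroxyls and a free phenol and must go to O6 only.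

The main difficulties are the quaternary C1, the absolute configuration of the isopropyl/alkyl tertiary carbinol at C4, the trans fusion, and a seven-membered ring with four functionalised carbons. The strategy rests on ring B: C9 is at the carbonyl oxidation level, 1,3 to C1 and 1,4 to C6. C1, C10, C9, C8 and C7 can therefore come from a 1-silyloxy vinylcyclopropane, and C5–C6 from an alkyne tethered through C2–C4.

## Retrosynthetic reasoning

**36 ⇐ 35 ⇐ 34 ⇐ 33.** The O–Si bonds of 35 are cut last. Before that, the C9–H bond is cut (enone 34) and then the C8=C14 bond (ketone 33). The C9 ketone is chosen as the precursor of both groups because it activates C8 for attaching C14 and offers a prochiral centre for a catalyst-controlled reduction. Forward, the methylenation must choose C8 over C10, and hydride must reach C9 from the β-face.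

**33 ⇐ 32 ⇐ 27 + 30.** The ester C–O bond is cut where O6 is the only free hydroxyl (O4 silylated, C9 ketalised), so no selection among hydroxyls is needed. Acid 30 is vanillic acid 28 with the phenol silylated.

**27 ⇐ 25 ⇐ 24 ⇐ 23.** The C5–H and C6–O bonds are cut together to the C5=C6 alkene of 25. One syn addition then creates the trans fusion and the C6 carbinol with their cis relationship, provided it comes from the face opposite the C1 methyl and O4. The ketal of 25 masks ketone 24, which is the hydrolysis product of silyl enol ether 23.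

**23 ⇐ 22.** This is the key disconnection: C1–C5 and C6–C7 are cut and both rings open to enyne 22. It is placed here because the cycloadduct carries exactly what ring B needs (C9 enol ether, C5=C6 alkene), the quaternary C1 is formed as the rings close, and C4 is already in place to direct it. The forward reaction must accept a fully substituted alkene terminus and read the C4 configuration.

**22 ⇐ 21 ⇐ 20.** The terminal alkyne is cut back to aldehyde 21 (one-carbon homologation supplies C6) and to primary silyl ether 20. The alkyne is unveiled last so that its acidic C–H never meets an organolithium and two alkynes never have to be told apart.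

**20 ⇐ 19 ⇐ 12 + 14.** The C9–C10 bond is cut between the alkenyl metal from iodide 12 and cyclopropanone 18, released from hemiacetal 14 (made from 13). The E geometry is fixed before the cyclopropane arrives.

**12 ⇐ 11 ⇐ 9.** The C1–CH3 and C10–I bonds are cut to terminal alkyne 9. Syn carbometalation defines the trisubstituted alkene.

**9 ⇐ 5 + 6; 5 ⇐ 4 ⇐ 3 ⇐ 1 + 2.** The C2–C3 bond is cut: epoxide 5 is opened at its CH2 by lithiated 6. The C4 configuration comes from Sharpless epoxidation of allylic alcohol 3. This is preferred to an enantioselective addition of an ethynyl group to a C4 carbonyl, because isopropyl and a primary alkyl chain are too alike for dependable face selection. The C4 centre is never touched again.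

## Alternatives that were turned down

**Alternative 1:** Ring A is annulated onto a preformed ring B by cutting C1–C2 and C4–C5. The partners are the silyloxy cycloheptenone A2 and the isopropyl-substituted silylallene A3. Forward, a strong Lewis acid activates A2, the CH2 terminus of A3 adds to the β-carbon C1, silicon shifts, and the metal enolate closes on the vinyl cation to give A1 (Danheiser annulation).

- For: it is convergent, forms two bonds and C1 in one step, delivers C6 as a ketone (no hydroboration of a hindered alkene) and carries the C9 oxygen from the start. On oxidation-state economy at C6 and C9 it is stronger than the chosen route.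
- Against: the acceptor is a β,β-disubstituted seven-membered enone, and facial control must come from the remote C9 silyloxy group across a flexible ring. The annulation is suprafacial, so A1 is cis-fused, while the target is trans-fused; epimerisation at C5 next to the C6 ketone would be expected to favour cis in an angular-methyl bicycle. The C9 oxygen of A1 is on the face opposite to the target. The C4 carbinol must still be carved, face-selectively, out of a tetrasubstituted vinylsilane.
- In exchange, the chosen route fixes C4 in the absolute sense before any ring exists and reaches the trans fusion by a syn addition.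

**Alternative 2:** Ring B is cut at C7–C8 and C1–C10, giving the cyclopentenyl silyloxydiene A5 and the silyloxy vinyldiazoacetate A6. Forward, a chiral dirhodium tetracarboxylate turns A6 into a vinylcarbenoid that cyclopropanates the terminal alkene of A5; the cis-divinylcyclopropane then undergoes Cope rearrangement to A4.

- For: it is catalytic and asymmetric, builds ring B and C1 in one operation, and leaves C6 and C9 oxygenated with the future C14 already on C8. In placing functionality on ring B it is clearly stronger than the chosen route (no hydroboration, no methylenation).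
- Against: the Cope step must bond to a fully substituted alkene carbon inside a cyclopentene. The cyclopropanated alkene is 1,1-disubstituted, where enantio- and cis-selectivity are less secure. A4 carries two silyl enol ethers that must be distinguished. Neither C4 (isopropyl addition to an enolisable, hindered ketone, guided only by the C1 methyl) nor the trans H5 is set.
- In exchange, the chosen route sets C4 first by a dependable epoxidation and then installs H5 and O6 together.

**Alternative 3:** The whole skeleton is traced to farnesyl diphosphate A8. Forward, a daucane-forming sesquiterpene cyclase ionises A8, forms C1–C10 and C4–C5 in one cationic cascade with a hydride shift to the isopropyl cation, and loses the C5 proton to give daucene A7.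

- For: all fifteen carbons, both rings and C1 arrive in one step. No chemical route, including the chosen one, matches this.
- Against: A7 is a hydrocarbon. The target needs net hydration of the tetrasubstituted C4=C5 alkene (O4 β, H5 α), oxygenation at C6, and an ene-type oxygenation that moves C8=C9 to the exocyclic position with O9 α. These are three site- and face-selective oxidations on two similar alkenes, the wrong one being the more electron-rich. Enzyme supply and the scale of A8 add to this.
- In exchange, the chosen route is longer, but every oxygen has a planned origin: C4 and C9 from building blocks, C6 from one hydroboration.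

Key step: step 12

Remark on numbering: skeletal carbons carry daucane numbers (C1 quaternary fusion carbon with CH3, C2 and C3 ring-A CH2, C4 isopropyl carbinol, C5 fusion CH, C6–C10 ring B; C14 is the exocyclic CH2 on C8).

Assumption: in step 2 diethyl D-(−)-tartrate is taken to give the (R)-epoxy alcohol, the same sense that gives (R)-glycidol from allyl alcohol; high enantiomeric excess is expected and is carried through unchanged.

## Steps

Step 1
Reactants: 1 prop-2-yn-1-ol; 2 isopropylmagnesium chloride
Product: 3 3-methyl-2-methylidenebutan-1-ol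
Conditions: 2 (2.5 equiv), CuI (10 mol %), THF, −10 °C → rt; aq. NH4Cl
Reagents that add atoms: none
Why: Copper-catalysed anti-carbomagnesiation of the propargylic alkoxide puts the isopropyl group on C2 through a cyclic alkenylmagnesium alkoxide, and hydrolysis gives the 2-substituted allylic alcohol; no stereocentre is formed.

Step 2
Reactants: 3 3-methyl-2-methylidenebutan-1-ol
Product: 4 [(2R)-2-(propan-2-yl)oxiran-2-yl]methanol
Conditions: Ti(OiPr)4 (10 mol %), diethyl D-(−)-tartrate (12 mol %), t-BuOOH, 4 Å molecular sieves, CH2Cl2, −20 °C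
Reagents that add atoms: tert-butyl hydroperoxide, CC(C)(C)OO
Why: Catalytic Sharpless asymmetric epoxidation; 2-substituted allylic alcohols are a dependable substrate class, and the tartrate chooses the alkene face, which sets the future C4 stereocentre by reagent control.

Step 3
Reactants: 4 [(2R)-2-(propan-2-yl)oxiran-2-yl]methanol
Product: 5 triethyl{[(2S)-2-(propan-2-yl)oxiran-2-yl]methoxy}silane
Conditions: Et3SiCl, imidazole, CH2Cl2, 0 °C
Reagents that add atoms: chlorotriethylsilane, CC[Si](Cl)(CC)CC
Why: Standard silylation of a primary alcohol; it removes the acidic proton before the organolithium step and makes the small epoxide non-volatile (the descriptor changes only because of CIP priorities).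

Step 4
Reactants: 5 triethyl{[(2S)-2-(propan-2-yl)oxiran-2-yl]methoxy}silane; 6 trimethyl(prop-1-yn-1-yl)silane
Product: 9 (2R)-2-(propan-2-yl)hept-6-yne-1,2-diol, via lithiated silylpropyne 7 (not isolated), via silylated hydroxyalkyne 8 (not isolated)
Conditions: 6, n-BuLi, THF, −40 °C; then 5, BF3·OEt2, −78 °C; aq. NaHCO3; then Bu4NF, THF, rt
Reagents that add atoms: none
Why: Propargylic lithiation of the silylpropyne, then Lewis-acid-assisted SN2 opening of the epoxide at its unsubstituted CH2 (the C2–C3 bond), which leaves the stereocentre untouched; fluoride then removes the C-silyl and O-silyl groups together.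

Step 5
Reactants: 9 (2R)-2-(propan-2-yl)hept-6-yne-1,2-diol
Product: 11 (2R,6E)-7-iodo-6-methyl-2-(propan-2-yl)hept-6-ene-1,2-diol, via alkenylalane 10 (not isolated)
Conditions: Me3Al (5 equiv), Cp2ZrCl2 (0.5 equiv), CH2Cl2, 0 °C → rt; then I2, THF, −30 → 0 °C
Reagents that add atoms: trimethylaluminium, C[Al](C)C; iodine, II
Why: Negishi zirconium-catalysed carboalumination adds CH3 and Al syn across the terminal alkyne with Al on the terminal carbon, and iodinolysis with retention gives the (E)-iodide; the hydroxyls travel as aluminium alkoxides.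

Step 6
Reactants: 11 (2R,6E)-7-iodo-6-methyl-2-(propan-2-yl)hept-6-ene-1,2-diol
Product: 12 (2R,6E)-7-iodo-6-methyl-2-(propan-2-yl)-1,2-bis[(triethylsilyl)oxy]hept-6-ene
Conditions: Et3SiOTf (2.5 equiv), 2,6-lutidine, CH2Cl2, −78 → 0 °C
Reagents that add atoms: triethylsilyl trifluoromethanesulfonate, CC[Si](CC)(CC)OS(=O)(=O)C(F)(F)F
Why: The silyl triflate silylates the primary and the hindered tertiary hydroxyl in one operation, as required before halogen–lithium exchange.

Step 7
Reactants: 13 (1-ethoxycyclopropoxy)trimethylsilane
Product: 14 1-ethoxycyclopropan-1-ol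
Conditions: MeOH, rt; concentrate
Reagents that add atoms: none
Why: Methanolysis of the silyl group of the mixed ketal gives the cyclopropanone hemiacetal, the storable cyclopropanone equivalent.

Step 8
Reactants: 12 (2R,6E)-7-iodo-6-methyl-2-(propan-2-yl)-1,2-bis[(triethylsilyl)oxy]hept-6-ene; 14 1-ethoxycyclopropan-1-ol
Product: 19 1-{(1E,5R)-2-methyl-5-(propan-2-yl)-5,6-bis[(triethylsilyl)oxy]hex-1-en-1-yl}cyclopropan-1-ol, via alkenyllithium 15 (not isolated), via alkenylmagnesium bromide 16 (not isolated), via magnesium hemiacetalate 17 (not isolated), via cyclopropanone 18 (not isolated)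
Conditions: 12, t-BuLi (2.1 equiv), Et2O, −78 °C; MgBr2·OEt2, −78 → 0 °C; added to 14 (2 equiv) + MeMgBr (2 equiv), THF, 0 °C; then 0 → 40 °C; aq. NH4Cl
Reagents that add atoms: none
Why: Iodine–lithium exchange and transmetalation proceed with retention of alkene geometry, and the alkenylmagnesium adds 1,2 to cyclopropanone, which the magnesium hemiacetalate releases in situ by loss of ethoxide (C9–C10 bond).

Step 9
Reactants: 19 1-{(1E,5R)-2-methyl-5-(propan-2-yl)-5,6-bis[(triethylsilyl)oxy]hex-1-en-1-yl}cyclopropan-1-ol
Product: 20 tert-butyl({1-[(1E,5R)-2-methyl-5-(propan-2-yl)-5,6-bis[(triethylsilyl)oxy]hex-1-en-1-yl]cyclopropyl}oxy)dimethylsilane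
Conditions: t-BuMe2SiOTf, 2,6-lutidine, CH2Cl2, −78 → 0 °C
Reagents that add atoms: tert-butyldimethylsilyl trifluoromethanesulfonate, CC(C)(C)[Si](C)(C)OS(=O)(=O)C(F)(F)F
Why: Silylation of the tertiary cyclopropanol under non-acidic conditions avoids ring expansion of the alkenylcyclopropanol and installs the donor group that will end as the C9 enol ether.

Step 10
Reactants: 20 tert-butyl({1-[(1E,5R)-2-methyl-5-(propan-2-yl)-5,6-bis[(triethylsilyl)oxy]hex-1-en-1-yl]cyclopropyl}oxy)dimethylsilane
Product: 21 (2R,5E)-6-{1-[(tert-butyldimethylsilyl)oxy]cyclopropyl}-5-methyl-2-(propan-2-yl)-2-[(triethylsilyl)oxy]hex-5-enal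
Conditions: (COCl)2, DMSO, CH2Cl2, −78 → −40 °C; Et3N, −78 °C → rt
Reagents that add atoms: none
Why: Direct Swern oxidation of a primary triethylsilyl ether: the activated sulfoxide cleaves the least hindered primary O–Si bond and oxidises the alkoxysulfonium ion in the same flask, while the two tertiary silyl ethers are too hindered and have no carbinol hydrogen.

Step 11
Reactants: 21 (2R,5E)-6-{1-[(tert-butyldimethylsilyl)oxy]cyclopropyl}-5-methyl-2-(propan-2-yl)-2-[(triethylsilyl)oxy]hex-5-enal
Product: 22 tert-butyldimethyl({1-[(1E,5R)-2-methyl-5-(propan-2-yl)-5-[(triethylsilyl)oxy]hept-1-en-6-yn-1-yl]cyclopropyl}oxy)silane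
Conditions: dimethyl (1-diazo-2-oxopropyl)phosphonate, K2CO3, MeOH, 0 °C → rt
Reagents that add atoms: dimethyl (1-diazo-2-oxopropyl)phosphonate, COP(=O)(OC)C(=[N+]=[N-])C(C)=O
Why: Ohira–Bestmann (Seyferth–Gilbert) homologation supplies C6 and gives the terminal alkyne; the aldehyde has no α-hydrogen, so the C4 centre cannot epimerise, and both silyl ethers tolerate K2CO3/MeOH.

Step 12
Reactants: 22 tert-butyldimethyl({1-[(1E,5R)-2-methyl-5-(propan-2-yl)-5-[(triethylsilyl)oxy]hept-1-en-6-yn-1-yl]cyclopropyl}oxy)silane
Product: 23 tert-butyl{[(3R,8aR)-8a-methyl-3-(propan-2-yl)-3-[(triethylsilyl)oxy]-1,2,3,5,6,8a-hexahydroazulen-7-yl]oxy}dimethylsilane (daucane numbering: 1R,4R; alkenes C5=C6 and C9=C10)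
Conditions: [Rh(CO)2Cl]2 (5 mol %), 1,2-dichloroethane (0.02 M), 70 °C
Reagents that add atoms: none
Why: Intramolecular rhodium-catalysed [5+2] cycloaddition of a vinylcyclopropane and an alkyne; the closest known reaction type is the [Rh(CO)2Cl]2-catalysed coupling of 1-silyloxy- and 1-alkoxyvinylcyclopropanes with alkynes and its tethered variant with substituted alkenes. Monovalent rhodium binds the alkyne and the alkene, cleaves the strained C9–C7 bond (helped by the silyloxy group on C9) to a trivalent π-allyl/alkyl rhodacycle, inserts the alkyne at the allyl terminus to form C5–C1, and joins C6 to C7 by reductive elimination. Ring A therefore closes in the insertion step as a five-membered ring through the three-atom tether (exo with respect to the alkyne), and ring B closes by reductive elimination from an eight-membered rhodacycle. C1 is the only new stereocentre and the C4 carbinol controls it: in the folded tether one C4 substituent must sit syn to the C1 methyl across the forming cyclopentene, and placing the oxygen there and the branched isopropyl group on the other face avoids a 1,3 methyl/isopropyl contact, which leads to the (1R,4R) adduct. The E alkene keeps the tether trans to the cyclopropane so the reactive s-cis conformer is reachable, and the two cyclopropane CH2 groups are equivalent, so ring opening raises no regiochemical question. The step needs cycloaddition to beat alkyne oligomerisation, which dilution and the tether secure, and it leaves the C9=C10 enol ether and the C5=C6 alkene as the two handles for the endgame.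

Step 13
Reactants: 23 tert-butyl{[(3R,8aR)-8a-methyl-3-(propan-2-yl)-3-[(triethylsilyl)oxy]-1,2,3,5,6,8a-hexahydroazulen-7-yl]oxy}dimethylsilane
Product: 24 (3R,8aR)-8a-methyl-3-(propan-2-yl)-3-[(triethylsilyl)oxy]-2,3,5,6,8,8a-hexahydroazulen-7(1H)-one (C9 ketone, C5=C6 alkene)
Conditions: Bu4NF (1.05 equiv), AcOH (1.2 equiv), THF, −20 → 0 °C
Reagents that add atoms: none
Why: Buffered fluoride cleaves the silyl enol ether far faster than the hindered tertiary triethylsilyl ether and avoids protic acid next to the allylic tertiary C4–O bond; protonation at C10 creates no stereocentre.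

Step 14
Reactants: 24 (3R,8aR)-8a-methyl-3-(propan-2-yl)-3-[(triethylsilyl)oxy]-2,3,5,6,8,8a-hexahydroazulen-7(1H)-one
Product: 25 ethylene ketal of 24 (1,3-dioxolane at C9; 1R,4R; C5=C6 alkene)
Conditions: Me3SiOCH2CH2OSiMe3 (2 equiv), Me3SiOTf (5 mol %), CH2Cl2, −78 → −20 °C; pyridine quench
Reagents that add atoms: 1,2-bis(trimethylsilyloxy)ethane, C[Si](C)(C)OCCO[Si](C)(C)C
Why: Silyl-transfer ketalisation runs aprotically at low temperature with catalytic Lewis acid, conditions chosen to spare the tertiary allylic silyl ether; the ketal shields C9 from borane.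

Step 15
Reactants: 25 ethylene ketal of 24
Product: 27 ethylene ketal of (3R,3aS,4S,8aR)-4-hydroxy-8a-methyl-3-(propan-2-yl)-3-[(triethylsilyl)oxy]octahydroazulen-7(1H)-one (daucane numbering: 1R,4R,5S,6S; 5α-H, 6α-OH, trans-fused), via alkylborane 26 (not isolated)
Conditions: BH3·THF (3 equiv), THF, 0 °C → rt; then NaOH aq., H2O2, 0 °C → rt
Reagents that add atoms: hydrogen peroxide, OO
Why: Hydroboration–oxidation places boron on the less substituted C6 and hydrogen on C5 in a syn addition from the α-face, opposite the C1 methyl and the C4 silyloxy group, and oxidation with retention gives the 6α-alcohol; C5 and C6 are set together, by analogy with α-face hydroboration of trisubstituted alkenes next to an angular methyl.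

Step 16
Reactants: 28 4-hydroxy-3-methoxybenzoic acid (vanillic acid)
Product: 30 4-[(tert-butyldimethylsilyl)oxy]-3-methoxybenzoic acid, via silyl ester 29 (not isolated)
Conditions: t-BuMe2SiCl (2.3 equiv), imidazole, DMF, rt; then AcOH/THF/H2O, rt
Reagents that add atoms: tert-butylchlorodimethylsilane, CC(C)(C)[Si](C)(C)Cl
Why: Bis-silylation followed by selective hydrolysis of the labile silyl ester leaves the phenol protected, so the acid cannot acylate itself.

Step 17
Reactants: 27 ethylene ketal alcohol (1R,4R,5S,6S); 30 4-[(tert-butyldimethylsilyl)oxy]-3-methoxybenzoic acid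
Product: 32 4-[(tert-butyldimethylsilyl)oxy]-3-methoxybenzoate of 27 (ester on O6), via mixed anhydride 31 (not isolated)
Conditions: 30, 2,4,6-Cl3C6H2COCl, Et3N, THF, rt; then 27, 4-(dimethylamino)pyridine, toluene, rt → 50 °C
Reagents that add atoms: none
Why: Yamaguchi esterification is a standard way to acylate hindered secondary alcohols; O6 is the only free hydroxyl, so no selectivity is required, and the C6 configuration is untouched.

Step 18
Reactants: 32 4-[(tert-butyldimethylsilyl)oxy]-3-methoxybenzoate of 27
Product: 33 (3R,3aS,4S,8aR)-8a-methyl-7-oxo-3-(propan-2-yl)-3-[(triethylsilyl)oxy]decahydroazulen-4-yl 4-[(tert-butyldimethylsilyl)oxy]-3-methoxybenzoate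
Conditions: pyridinium p-toluenesulfonate (0.2 equiv), acetone/H2O (10:1), 50 °C
Reagents that add atoms: water, O
Why: Mild acid-catalysed ketal hydrolysis; the hindered tertiary silyl ether (no longer allylic), the aryl silyl ether and the ester should survive this weak acid.

Step 19
Reactants: 33 keto ester (C9 ketone)
Product: 34 (3R,3aS,4S,8aR)-8a-methyl-6-methylidene-7-oxo-3-(propan-2-yl)-3-[(triethylsilyl)oxy]decahydroazulen-4-yl 4-[(tert-butyldimethylsilyl)oxy]-3-methoxybenzoate
Conditions: (CH2O)n (3 equiv), iPr2NH2+ CF3CO2− (1 equiv), CF3CO2H (10 mol %), THF, 65 °C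
Reagents that add atoms: formaldehyde (as paraformaldehyde), C=O
Why: Mannich-type α-methylenation (aminomethylation, then elimination of the amine) under weakly acidic conditions; it takes place at C8 because C10 is neopentylic next to the quaternary C1, and no strong base is used that could trigger acyl transfer from O6.

Step 20
Reactants: 34 α-methylene ketone
Product: 35 (3R,3aS,4S,7S,8aR)-7-hydroxy-8a-methyl-6-methylidene-3-(propan-2-yl)-3-[(triethylsilyl)oxy]decahydroazulen-4-yl 4-[(tert-butyldimethylsilyl)oxy]-3-methoxybenzoate
Conditions: (3aR)-1-methyl-3,3-diphenyltetrahydro-1H,3H-pyrrolo[1,2-c][1,3,2]oxazaborole (0.3 equiv), catecholborane (1.5 equiv), toluene, −78 °C; aq. work-up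
Reagents that add atoms: none
Why: Corey–Bakshi–Shibata reduction: with the sp2 carbon C8 as the large group and the C10 methylene as the small one, the (R)-oxazaborolidine should deliver hydride to the β-face and give the (9S)-carbinol by 1,2-reduction; catecholborane is used because it does not hydroborate the exocyclic alkene.

Step 21
Reactants: 35 bis-silylated allylic alcohol
Product: 36 (3R,3aS,4S,7S,8aR)-3,7-dihydroxy-8a-methyl-6-methylidene-3-(propan-2-yl)decahydroazulen-4-yl 4-hydroxy-3-methoxybenzoate (the target; daucane numbering 1R,4R,5S,6S,9S)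
Conditions: Bu4NF (3 equiv), AcOH (3 equiv), THF, 0 °C → rt
Reagents that add atoms: none
Why: Buffered fluoride removes the aryl silyl ether and the tertiary triethylsilyl ether in one operation; the near-neutral medium avoids ester migration or cleavage and leaves the allylic alcohol and exocyclic alkene alone.

## Compound list

1 | prop-2-yn-1-ol | C#CCO | starting material
2 | isopropylmagnesium chloride | CC(C)[Mg]Cl | starting material
3 | 3-methyl-2-methylidenebutan-1-ol | CC(C)C(=C)CO | intermediate
4 | [(2R)-2-(propan-2-yl)oxiran-2-yl]methanol | OC[C@]1(C(C)C)CO1 | intermediate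
5 | triethyl{[(2S)-2-(propan-2-yl)oxiran-2-yl]methoxy}silane | CC[Si](CC)(CC)OC[C@]1(C(C)C)CO1 | intermediate
6 | trimethyl(prop-1-yn-1-yl)silane | CC#C[Si](C)(C)C | starting material
7 | [3-(trimethylsilyl)prop-2-yn-1-yl]lithium (not isolated) | [Li]CC#C[Si](C)(C)C | intermediate
8 | (2R)-2-(propan-2-yl)-1-[(triethylsilyl)oxy]-7-(trimethylsilyl)hept-6-yn-2-ol (not isolated) | CC[Si](CC)(CC)OC[C@](O)(C(C)C)CCC#C[Si](C)(C)C | intermediate
9 | (2R)-2-(propan-2-yl)hept-6-yne-1,2-diol | OC[C@](O)(C(C)C)CCC#C | intermediate
10 | (E)-alkenyldimethylalane from 9, hydroxyls as dimethylaluminium alkoxides (not isolated) | C[Al](C)OC[C@](O[Al](C)C)(C(C)C)CC/C(C)=C/[Al](C)C | intermediate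
11 | (2R,6E)-7-iodo-6-methyl-2-(propan-2-yl)hept-6-ene-1,2-diol | OC[C@](O)(C(C)C)CC/C(C)=C/I | intermediate
12 | (2R,6E)-7-iodo-6-methyl-2-(propan-2-yl)-1,2-bis[(triethylsilyl)oxy]hept-6-ene | CC[Si](CC)(CC)OC[C@](O[Si](CC)(CC)CC)(C(C)C)CC/C(C)=C/I | intermediate
13 | (1-ethoxycyclopropoxy)trimethylsilane | CCOC1(O[Si](C)(C)C)CC1 | starting material
14 | 1-ethoxycyclopropan-1-ol | CCOC1(O)CC1 | intermediate
15 | [(1E,5R)-2-methyl-5-(propan-2-yl)-5,6-bis[(triethylsilyl)oxy]hex-1-en-1-yl]lithium (not isolated) | CC[Si](CC)(CC)OC[C@](O[Si](CC)(CC)CC)(C(C)C)CC/C(C)=C/[Li] | intermediate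
16 | [(1E,5R)-2-methyl-5-(propan-2-yl)-5,6-bis[(triethylsilyl)oxy]hex-1-en-1-yl]magnesium bromide (not isolated) | CC[Si](CC)(CC)OC[C@](O[Si](CC)(CC)CC)(C(C)C)CC/C(C)=C/[Mg]Br | intermediate
17 | bromomagnesium 1-ethoxycyclopropan-1-olate (not isolated) | CCOC1(O[Mg]Br)CC1 | intermediate
18 | cyclopropanone (not isolated) | O=C1CC1 | intermediate
19 | 1-{(1E,5R)-2-methyl-5-(propan-2-yl)-5,6-bis[(triethylsilyl)oxy]hex-1-en-1-yl}cyclopropan-1-ol | CC[Si](CC)(CC)OC[C@](O[Si](CC)(CC)CC)(C(C)C)CC/C(C)=C/C1(O)CC1 | intermediate
20 | tert-butyl({1-[(1E,5R)-2-methyl-5-(propan-2-yl)-5,6-bis[(triethylsilyl)oxy]hex-1-en-1-yl]cyclopropyl}oxy)dimethylsilane | CC[Si](CC)(CC)OC[C@](O[Si](CC)(CC)CC)(C(C)C)CC/C(C)=C/C1(O[Si](C)(C)C(C)(C)C)CC1 | intermediate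
21 | (2R,5E)-6-{1-[(tert-butyldimethylsilyl)oxy]cyclopropyl}-5-methyl-2-(propan-2-yl)-2-[(triethylsilyl)oxy]hex-5-enal | O=C[C@](O[Si](CC)(CC)CC)(C(C)C)CC/C(C)=C/C1(O[Si](C)(C)C(C)(C)C)CC1 | intermediate
22 | tert-butyldimethyl({1-[(1E,5R)-2-methyl-5-(propan-2-yl)-5-[(triethylsilyl)oxy]hept-1-en-6-yn-1-yl]cyclopropyl}oxy)silane | C#C[C@](O[Si](CC)(CC)CC)(C(C)C)CC/C(C)=C/C1(O[Si](C)(C)C(C)(C)C)CC1 | intermediate
23 | tert-butyl{[(3R,8aR)-8a-methyl-3-(propan-2-yl)-3-[(triethylsilyl)oxy]-1,2,3,5,6,8a-hexahydroazulen-7-yl]oxy}dimethylsilane | C1CC=C2[C@](C)(CC[C@@]2(O[Si](CC)(CC)CC)C(C)C)C=C1O[Si](C)(C)C(C)(C)C | intermediate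
24 | (3R,8aR)-8a-methyl-3-(propan-2-yl)-3-[(triethylsilyl)oxy]-2,3,5,6,8,8a-hexahydroazulen-7(1H)-one | O=C1CCC=C2[C@](C)(CC[C@@]2(O[Si](CC)(CC)CC)C(C)C)C1 | intermediate
25 | ethylene ketal of 24 (dioxolane at C9) | C1CC=C2[C@](C)(CC[C@@]2(O[Si](CC)(CC)CC)C(C)C)CC13OCCO3 | intermediate
26 | C6 alkylborane from 25, 5α-H and 6α-BH2 (not isolated) | C1C[C@H](B)[C@@H]2[C@](C)(CC[C@@]2(O[Si](CC)(CC)CC)C(C)C)CC13OCCO3 | intermediate
27 | ethylene ketal of (3R,3aS,4S,8aR)-4-hydroxy-8a-methyl-3-(propan-2-yl)-3-[(triethylsilyl)oxy]octahydroazulen-7(1H)-one | C1C[C@H](O)[C@@H]2[C@](C)(CC[C@@]2(O[Si](CC)(CC)CC)C(C)C)CC13OCCO3 | intermediate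
28 | 4-hydroxy-3-methoxybenzoic acid (vanillic acid) | COc1cc(C(=O)O)ccc1O | starting material
29 | tert-butyldimethylsilyl 4-[(tert-butyldimethylsilyl)oxy]-3-methoxybenzoate (not isolated) | COc1cc(C(=O)O[Si](C)(C)C(C)(C)C)ccc1O[Si](C)(C)C(C)(C)C | intermediate
30 | 4-[(tert-butyldimethylsilyl)oxy]-3-methoxybenzoic acid | COc1cc(C(=O)O)ccc1O[Si](C)(C)C(C)(C)C | intermediate
31 | 4-[(tert-butyldimethylsilyl)oxy]-3-methoxybenzoic 2,4,6-trichlorobenzoic anhydride (not isolated) | COc1cc(C(=O)OC(=O)c2c(Cl)cc(Cl)cc2Cl)ccc1O[Si](C)(C)C(C)(C)C | intermediate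
32 | 4-[(tert-butyldimethylsilyl)oxy]-3-methoxybenzoate of 27 (ester on O6) | C1C[C@H](OC(=O)c2ccc(O[Si](C)(C)C(C)(C)C)c(OC)c2)[C@@H]2[C@](C)(CC[C@@]2(O[Si](CC)(CC)CC)C(C)C)CC13OCCO3 | intermediate
33 | (3R,3aS,4S,8aR)-8a-methyl-7-oxo-3-(propan-2-yl)-3-[(triethylsilyl)oxy]decahydroazulen-4-yl 4-[(tert-butyldimethylsilyl)oxy]-3-methoxybenzoate | C1C[C@H](OC(=O)c2ccc(O[Si](C)(C)C(C)(C)C)c(OC)c2)[C@@H]2[C@](C)(CC[C@@]2(O[Si](CC)(CC)CC)C(C)C)CC1=O | intermediate
34 | (3R,3aS,4S,8aR)-8a-methyl-6-methylidene-7-oxo-3-(propan-2-yl)-3-[(triethylsilyl)oxy]decahydroazulen-4-yl 4-[(tert-butyldimethylsilyl)oxy]-3-methoxybenzoate | C=C1C[C@H](OC(=O)c2ccc(O[Si](C)(C)C(C)(C)C)c(OC)c2)[C@@H]2[C@](C)(CC[C@@]2(O[Si](CC)(CC)CC)C(C)C)CC1=O | intermediate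
35 | (3R,3aS,4S,7S,8aR)-7-hydroxy-8a-methyl-6-methylidene-3-(propan-2-yl)-3-[(triethylsilyl)oxy]decahydroazulen-4-yl 4-[(tert-butyldimethylsilyl)oxy]-3-methoxybenzoate | C=C1C[C@H](OC(=O)c2ccc(O[Si](C)(C)C(C)(C)C)c(OC)c2)[C@@H]2[C@](C)(CC[C@@]2(O[Si](CC)(CC)CC)C(C)C)C[C@@H]1O | intermediate
36 | (3R,3aS,4S,7S,8aR)-3,7-dihydroxy-8a-methyl-6-methylidene-3-(propan-2-yl)decahydroazulen-4-yl 4-hydroxy-3-methoxybenzoate | C=C1C[C@H](OC(=O)c2ccc(O)c(OC)c2)[C@@H]2[C@](C)(CC[C@@]2(O)C(C)C)C[C@@H]1O | target

## Step count and least certain steps

Total: 21 steps. Longest linear sequence: 19 steps (steps 1–6, 8–15 and 17–21; steps 7 and 16 prepare side components).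

**Step 12 (key step).** Two processes are most likely to fail. Alkyne insertion at the fully substituted allyl terminus may be slow, so alkyne oligomerisation and isomerisation of the vinylcyclopropane could take over. The facial choice at C1 may be poor, because the two C4 substituents (isopropyl and silyloxy) differ little in effective size. Fallback: set out from 22 and return to 23 with [CpRu(MeCN)3]PF6 (10 mol %) in acetone, rt → 50 °C. This is a change of mechanism rather than of solvent or temperature. Divalent ruthenium first couples the alkyne and the alkene oxidatively to a ruthenacyclopentene (C1–C5 formed first, by a step known to accept more substituted alkenes) and opens the cyclopropane afterwards. The bond that is hard for rhodium is therefore made in a different elementary step, and the tether folds against a cyclopentadienyl ligand. The fallback makes no new compound (F0).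

**Step 15.** Most likely is borane addition from the β-face, or poor discrimination between faces, because the α-face carries the C4 isopropyl group; addition to an alkene flanked by two fully substituted carbons may also be slow.

**Step 20.** Most likely is substrate control opposing the catalyst: hydride delivery anti to the C1 methyl would give the C9 epimer. Conjugate reduction of the exocyclic enone is a second risk. Fallback: set out from 34 and accept substrate control. Luche reduction (NaBH4, CeCl3·7H2O, MeOH, −78 °C) gives the 9-epi allylic alcohol F1. Mitsunobu inversion with chloroacetic acid (PPh3, diisopropyl azodicarboxylate, toluene) gives the (9S)-chloroacetate F2, and thiourea/NaHCO3 in ethanol removes the chloroacetyl group selectively to return 35. If the small hydride gives 35 directly, the inversion is not needed.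

**Step 19.** Most likely are incomplete aminomethylation at a ketone whose C8 is β to a bulky ester-bearing carbon, partial loss of the aryl silyl ether on heating with the ammonium salt, and conjugate addition of amine to the product. Fallback: set out from 33 and attach C14 as a hydroxymethyl group. Me3SiOTf/Et3N (CH2Cl2, 0 °C) gives the C8=C9 trimethylsilyl enol ether F3 (the C10 side is neopentylic). A Mukaiyama aldol reaction with aqueous formaldehyde catalysed by Yb(OTf)3 (THF, rt) gives the 8-hydroxymethyl ketone F4. Mesylation and elimination (MeSO2Cl, Et3N, then DBU, CH2Cl2, 0 °C) return 34.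

**Step 8.** Most likely are slow release of cyclopropanone from the magnesium hemiacetalate, so the alkenylmagnesium is consumed by proton sources, and ring opening of the magnesium cyclopropanolate on warming. Fallback: set out from 12 and build the cyclopropanol from an ester. Palladium-catalysed methoxycarbonylation (Pd(OAc)2, PPh3, CO 1 atm, Et3N, MeOH/DMF, 50 °C) gives the (E)-enoate F5 with retention of geometry. Kulinkovich cyclopropanation (EtMgBr, Ti(OiPr)4, THF, 0 °C → rt) returns cyclopropanol 19.

## Further compounds

F0 | step 12 | none | none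
F1 | step 20 | C9 epimer (9R) of allylic alcohol 35 | C=C1C[C@H](OC(=O)c2ccc(O[Si](C)(C)C(C)(C)C)c(OC)c2)[C@@H]2[C@](C)(CC[C@@]2(O[Si](CC)(CC)CC)C(C)C)C[C@H]1O
F2 | step 20 | (9S)-chloroacetate of 35 | C=C1C[C@H](OC(=O)c2ccc(O[Si](C)(C)C(C)(C)C)c(OC)c2)[C@@H]2[C@](C)(CC[C@@]2(O[Si](CC)(CC)CC)C(C)C)C[C@@H]1OC(=O)CCl
F3 | step 19 | C8=C9 trimethylsilyl enol ether of keto ester 33 | C[Si](C)(C)OC1=CC[C@H](OC(=O)c2ccc(O[Si](C)(C)C(C)(C)C)c(OC)c2)[C@@H]2[C@](C)(CC[C@@]2(O[Si](CC)(CC)CC)C(C)C)C1
F4 | step 19 | 8-(hydroxymethyl) derivative of keto ester 33 (C8 epimers) | OCC1C[C@H](OC(=O)c2ccc(O[Si](C)(C)C(C)(C)C)c(OC)c2)[C@@H]2[C@](C)(CC[C@@]2(O[Si](CC)(CC)CC)C(C)C)CC1=O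
F5 | step 8 | methyl (2E,6R)-3-methyl-6-(propan-2-yl)-6,7-bis[(triethylsilyl)oxy]hept-2-enoate | CC[Si](CC)(CC)OC[C@](O[Si](CC)(CC)CC)(C(C)C)CC/C(C)=C/C(=O)OC
A1 | alternative 1 | cis-fused 9-[(tert-butyldimethylsilyl)oxy]-1-methyl-4-(propan-2-yl)-3-(trimethylsilyl)bicyclo[5.3.0]dec-3-en-6-one (daucane numbering) | C1CC(=O)[C@H]2[C@](C)(CC([Si](C)(C)C)=C2C(C)C)C[C@H]1O[Si](C)(C)C(C)(C)C
A2 | alternative 1 | (5S)-5-[(tert-butyldimethylsilyl)oxy]-3-methylcyclohept-2-en-1-one | CC1=CC(=O)CC[C@H](O[Si](C)(C)C(C)(C)C)C1
A3 | alternative 1 | trimethyl(4-methylpenta-1,2-dien-3-yl)silane | C=C=C(C(C)C)[Si](C)(C)C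
A4 | alternative 2 | methyl 6,9-bis[(tert-butyldimethylsilyl)oxy]-4,4-(ethylenedioxy)-1-methylbicyclo[5.3.0]deca-5,8-diene-8-carboxylate (daucane numbering) | COC(=O)C1=C(O[Si](C)(C)C(C)(C)C)C[C@@]2(C)CCC3(OCCO3)C2=C(O[Si](C)(C)C(C)(C)C)C1
A5 | alternative 2 | tert-butyl{[1-(7-methyl-1,4-dioxaspiro[4.4]non-6-en-6-yl)ethenyl]oxy}dimethylsilane | C=C(O[Si](C)(C)C(C)(C)C)C1=C(C)CCC12OCCO2
A6 | alternative 2 | methyl 3-[(tert-butyldimethylsilyl)oxy]-2-diazobut-3-enoate | COC(=O)C(=[N+]=[N-])C(=C)O[Si](C)(C)C(C)(C)C
A7 | alternative 3 | daucene (dauca-4,8-diene) | CC1=CC[C@@]2(C)CCC(C(C)C)=C2CC1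
A8 | alternative 3 | (2E,6E)-farnesyl diphosphate | CC(C)=CCC/C(C)=C/CC/C(C)=C/COP(=O)(O)OP(=O)(O)O
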